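**Retrosynthetic overview**
1. Feature: in ring C the O1–C8a–C4a–C4 fragment is an ortho-quinone methide of ring A, and C2–C3 is a 4-hydroxystyrene that carries the C3 oxygen as an enol acetate. Ring C is therefore cut at C3–C4 and O1–C2 ([4+2], three stereocentres).
2. The quinone methide is generated as its C4-methoxy form from a salicylaldehyde and HC(OMe)3, so C4 arrives at the alcohol oxidation level. After the cycloaddition: OMe → OH → C=O, then deprotection.
3. Ring A piece: 2,4,6-trihydroxybenzaldehyde. The one hydrogen-bonded OH left after bis-MOM protection marks O5; it directs iodination to the future C6 and is then methylated. The iodide is replaced by geranyl through SN2 alkylation of the aryl metal.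
4. Ring B piece: the E enol acetate comes from (E)-4-(4-hydroxyphenyl)but-3-en-2-one by Baeyer–Villiger oxidation.
5. Ring order: rings A and B are bought as arenes; ring C is the only ring formed, in the key step.

Key step: step 10

Numbering: flavan numbering is used (O1, C2, C3, C4, C4a, C5–C8, C8a), primes for ring B, double primes for the side chain; "geranyl" means (2E)-3,7-dimethylocta-2,6-dien-1-yl and TBS means tert-butyldimethylsilyl.
Assumption: whichever enantiomer of TRIP delivers the (2R,3S,4R) adduct is taken; the sense of induction cannot be predicted with confidence, and the choice is fixed by the first run.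
Remark: the geranyl group is not introduced by a para-Claisen–Cope rearrangement of an aryl geranyl ether, because that passes through a tertiary linalyl-type centre and can return the C2''=C3'' bond as an E/Z mixture; SN2 alkylation of an aryl metal leaves that bond untouched.
Assumption: the trihydroxybenzaldehyde, geranyl bromide and the hydroxy enone are taken as commercial.

**Route**

Step 1
Reactants: 1 2,4,6-trihydroxybenzaldehyde
Product: 2 2-hydroxy-4,6-bis(methoxymethoxy)benzaldehyde
Conditions: MOMCl (2.2 equiv), i-Pr2NEt, CH2Cl2, 0 °C → rt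
Reagents that add atoms: chloromethyl methyl ether, COCCl
Why: O-alkylation (MOM protection) takes the 4-OH and one of the two equivalent ortho hydroxyls, while the remaining ortho OH is held in a hydrogen bond to the aldehyde and stays free, which marks the oxygen that becomes O5.

Step 2
Reactants: 2 2-hydroxy-4,6-bis(methoxymethoxy)benzaldehyde
Product: 3 2-hydroxy-3-iodo-4,6-bis(methoxymethoxy)benzaldehyde
Conditions: BnMe3N·ICl2 (1.05 equiv), NaHCO3, CH2Cl2/MeOH, rt
Reagents that add atoms: benzyltrimethylammonium dichloroiodate, C[N+](C)(C)Cc1ccccc1.Cl[I-]Cl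
Why: Electrophilic aromatic iodination of a phenol should go ortho to the free, chelated OH at C3, which is flanked by only one MOM ether whereas C5 lies between two, the same preference by which 5-hydroxy-7-alkoxyflavones are iodinated at C6; bicarbonate keeps the MOM groups safe from HCl.

Step 3
Reactants: 3 2-hydroxy-3-iodo-4,6-bis(methoxymethoxy)benzaldehyde
Product: 4 3-iodo-2-methoxy-4,6-bis(methoxymethoxy)benzaldehyde
Conditions: MeI, K2CO3, DMF, rt
Reagents that add atoms: iodomethane, CI
Why: Williamson O-methylation of the only free phenol fixes the future 5-OMe between the aldehyde carbon and the carbon that will carry the geranyl group.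

Step 4
Reactants: 4 3-iodo-2-methoxy-4,6-bis(methoxymethoxy)benzaldehyde; 5 geranyl bromide
Product: 9 3-geranyl-2-methoxy-4,6-bis(methoxymethoxy)benzaldehyde, via lithium α-amino alkoxide 6 (not isolated), via aryllithium 7 (not isolated), via geranylated lithium α-amino alkoxide 8 (not isolated)
Conditions: LiN(Me)CH2CH2NMe2 (from the amine and n-BuLi), THF, −78 °C; n-BuLi, −78 °C; CuBr·SMe2 (10 mol%), 5, −78 → 0 °C; H2O
Reagents that add atoms: none
Why: Comins-type in situ masking of the aldehyde as a lithium α-amino alkoxide, iodine–lithium exchange and copper-catalysed SN2 allylation of the aryl metal with geranyl bromide should deliver the linear geranyl arene with the C2''=C3'' bond untouched (E kept), and water returns the aldehyde.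

Step 5
Reactants: 9 3-geranyl-2-methoxy-4,6-bis(methoxymethoxy)benzaldehyde
Product: 10 3-geranyl-4,6-dihydroxy-2-methoxybenzaldehyde
Conditions: 3 M aq. HCl, MeOH, 40 °C
Reagents that add atoms: none
Why: Acid-catalysed acetal exchange removes both MOM groups under conditions of the kind routinely tolerated by prenylated phenols, and any dimethyl acetal of the aldehyde reverts on aqueous work-up.

Step 6
Reactants: 10 3-geranyl-4,6-dihydroxy-2-methoxybenzaldehyde
Product: 11 4-(tert-butyldimethylsilyloxy)-3-geranyl-6-hydroxy-2-methoxybenzaldehyde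
Conditions: TBSCl (1.05 equiv), imidazole, DMF, 0 °C
Reagents that add atoms: tert-butyldimethylsilyl chloride, CC(C)(C)[Si](C)(C)Cl
Why: Selective O-silylation takes the 4-OH, which is para to the aldehyde, more acidic and not hydrogen-bonded, and leaves the chelated 6-OH free to serve as the quinone methide oxygen.

Step 7
Reactants: 12 (E)-4-(4-hydroxyphenyl)but-3-en-2-one
Product: 13 (E)-4-[4-(tert-butyldimethylsilyloxy)phenyl]but-3-en-2-one
Conditions: TBSCl, imidazole, CH2Cl2, rt
Reagents that add atoms: tert-butyldimethylsilyl chloride, CC(C)(C)[Si](C)(C)Cl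
Why: Imidazole-promoted silylation masks the phenol, which would otherwise be oxidised by the peroxy reagent of the next step.

Step 8
Reactants: 13 (E)-4-[4-(tert-butyldimethylsilyloxy)phenyl]but-3-en-2-one
Product: 14 (E)-2-[4-(tert-butyldimethylsilyloxy)phenyl]ethenyl acetate
Conditions: (BnSe)2 (5 mol%), 30% aq. H2O2, MeCN, rt
Reagents that add atoms: hydrogen peroxide, OO
Why: In this organoselenium-catalysed Baeyer–Villiger oxidation of an α,β-unsaturated methyl ketone the electron-rich alkenyl group migrates in preference to methyl with retention of geometry, so the E enone gives the E enol acetate.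

Step 9
Reactants: 14 (E)-2-[4-(tert-butyldimethylsilyloxy)phenyl]ethenyl acetate
Product: 15 (E)-2-(4-hydroxyphenyl)ethenyl acetate
Conditions: HF·pyridine, pyridine, THF, 0 °C
Reagents that add atoms: none
Why: Fluoride-driven cleavage of the aryl silyl ether at weakly acidic, buffered pH leaves the enol ester intact and frees the phenol that the catalyst will bind.

Step 10
Reactants: 11 4-(tert-butyldimethylsilyloxy)-3-geranyl-6-hydroxy-2-methoxybenzaldehyde; 15 (E)-2-(4-hydroxyphenyl)ethenyl acetate
Product: 18 2,3-trans-3,4-trans-(2R,3S,4R)-3-acetoxy-7-(tert-butyldimethylsilyloxy)-6-geranyl-2-(4-hydroxyphenyl)-4,5-dimethoxychroman, via dimethyl acetal 16 (not isolated), via methoxy ortho-quinone methide 17 (not isolated)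
Conditions: HC(OMe)3 (2 equiv), TRIP [3,3'-bis(2,4,6-triisopropylphenyl)-1,1'-binaphthyl-2,2'-diyl hydrogen phosphate] (10 mol%, the enantiomer that gives the drawn configuration), 15 (2 equiv), 5 Å MS, PhMe, −20 °C → rt
Reagents that add atoms: trimethyl orthoformate, COC(OC)OC
Why: Proposed new method: the phosphoric acid converts 11 and HC(OMe)3 into acetal 16, which loses methanol to the C4-methoxy ortho-quinone methide 17 (O1=C8a–C4a=C4) held as a hydrogen-bonded ion pair by the chiral phosphate; the acetoxy-bearing carbon of 15 then bonds to C4, because the 4-hydroxyphenyl group is a stronger donor than the acyloxy oxygen, and positive charge builds at benzylic C2. Ring C closes when O1 adds to C2, either within one asynchronous inverse-demand hetero-Diels–Alder transition state or, after a Mukaiyama–Prins-type addition, by 6-exo-trig capture of the para-quinone-methide-like cation. The closest known reactions are the acid-promoted [4+2] of styrenes with 4-alkoxy ortho-quinone methides made from salicylaldehydes and orthoformates, and phosphoric-acid-catalysed enantioselective cycloadditions of hydroxystyrenes with ortho-quinone methides; an enol ester as the 2π partner is the untested element. C3 is set in the C–C bond-forming event by the catalyst, which binds the quinone methide oxygen and the free 4'-OH together and so exposes one face of the E enol ester; C2 follows from suprafacial addition to the E alkene (in the stepwise limit, from closure through a chair with the aryl group equatorial), giving 2,3-trans; C4 ends trans to C3 under thermodynamic control, since the C4 ether can re-ionise under the acid. The step needs regioselectivity (acetoxy carbon to C4), chemoselectivity over the geranyl alkenes and over Friedel–Crafts attack at C8, and enantiofacial control; these rest on the vinylogous-enol character of the 4-hydroxystyrene, its use in excess, the 7-O-silyl group flanking C8, and the bifunctional catalyst.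

Step 11
Reactants: 18 (2R,3S,4R)-3-acetoxy-7-(tert-butyldimethylsilyloxy)-6-geranyl-2-(4-hydroxyphenyl)-4,5-dimethoxychroman
Product: 19 (2R,3S,4R)-3-acetoxy-7-(tert-butyldimethylsilyloxy)-2-[4-(tert-butyldimethylsilyloxy)phenyl]-6-geranyl-4,5-dimethoxychroman
Conditions: TBSCl, imidazole, DMF, 0 °C → rt
Reagents that add atoms: tert-butyldimethylsilyl chloride, CC(C)(C)[Si](C)(C)Cl
Why: Silylation of the 4'-phenol stops ring B from opening ring C through a para-quinone methide in the acidic step that follows and makes it inert to the periodinane.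

Step 12
Reactants: 19 (2R,3S,4R)-3-acetoxy-7-(tert-butyldimethylsilyloxy)-2-[4-(tert-butyldimethylsilyloxy)phenyl]-6-geranyl-4,5-dimethoxychroman
Product: 20 (2R,3S,4R)-3-acetoxy-7-(tert-butyldimethylsilyloxy)-2-[4-(tert-butyldimethylsilyloxy)phenyl]-6-geranyl-5-methoxychroman-4-ol (the C4 epimer is equally usable)
Conditions: PPTS (cat.), acetone/H2O (10:1), 0 °C → rt
Reagents that add atoms: water, O
Why: SN1 solvolysis of the benzylic C4 methyl ether works under very mild acid because the C4 cation is stabilised by O1, 5-OMe and 7-OSi (ortho, ortho, para), and the C4 configuration is of no consequence since C4 is oxidised next while C2 and C3 are not involved.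

Step 13
Reactants: 20 (2R,3S,4R)-3-acetoxy-7-(tert-butyldimethylsilyloxy)-2-[4-(tert-butyldimethylsilyloxy)phenyl]-6-geranyl-5-methoxychroman-4-ol
Product: 21 (2R,3R)-3-acetoxy-7-(tert-butyldimethylsilyloxy)-2-[4-(tert-butyldimethylsilyloxy)phenyl]-6-geranyl-5-methoxychroman-4-one
Conditions: Dess–Martin periodinane, NaHCO3, CH2Cl2, 0 °C → rt
Reagents that add atoms: none
Why: Dess–Martin oxidation of the secondary benzylic alcohol gives the aryl ketone under buffered, non-basic conditions that leave C3, the geranyl alkenes (including the C1'' methylene) and both aryl silyl ethers untouched.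

Step 14
Reactants: 21 (2R,3R)-3-acetoxy-7-(tert-butyldimethylsilyloxy)-2-[4-(tert-butyldimethylsilyloxy)phenyl]-6-geranyl-5-methoxychroman-4-one
Product: 22 (2R,3R)-3-acetoxy-6-geranyl-7-hydroxy-2-(4-hydroxyphenyl)-5-methoxychroman-4-one
Conditions: HF·pyridine, pyridine, THF, 0 °C → rt
Reagents that add atoms: none
Why: Fluoride-driven Si–O cleavage removes both aryl silyl ethers at buffered acidic pH, where no phenoxide forms that could epimerise C2 or C3.

Step 15
Reactants: 22 (2R,3R)-3-acetoxy-6-geranyl-7-hydroxy-2-(4-hydroxyphenyl)-5-methoxychroman-4-one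
Product: 23 (2R,3R)-6-geranyl-3,7-dihydroxy-2-(4-hydroxyphenyl)-5-methoxychroman-4-one (target, CNP0177937.1)
Conditions: NH3 (2 M in MeOH), 0 °C, Ar
Reagents that add atoms: none
Why: Ammonolysis of the acetate, which is activated by the adjacent C4 ketone, should proceed under cold, weakly basic conditions short of those that epimerise or ring-open dihydroflavonols.

**Compound list**
1 | 2,4,6-trihydroxybenzaldehyde | O=Cc1c(O)cc(O)cc1O | starting material
2 | 2-hydroxy-4,6-bis(methoxymethoxy)benzaldehyde | O=Cc1c(O)cc(OCOC)cc1OCOC | intermediate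
3 | 2-hydroxy-3-iodo-4,6-bis(methoxymethoxy)benzaldehyde | O=Cc1c(O)c(I)c(OCOC)cc1OCOC | intermediate
4 | 3-iodo-2-methoxy-4,6-bis(methoxymethoxy)benzaldehyde | O=Cc1c(OC)c(I)c(OCOC)cc1OCOC | intermediate
5 | geranyl bromide, (2E)-1-bromo-3,7-dimethylocta-2,6-diene | CC(C)=CCC/C(C)=C/CBr | starting material
6 | lithium α-amino alkoxide of 4 (aldehyde carbon bearing OLi and N(Me)CH2CH2NMe2) | [Li+].[O-]C(N(C)CCN(C)C)c1c(OC)c(I)c(OCOC)cc1OCOC | intermediate
7 | aryllithium (6 with C3–I replaced by C3–Li) | [Li+].[O-]C(N(C)CCN(C)C)c1c(OC)c([Li])c(OCOC)cc1OCOC | intermediate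
8 | geranylated lithium α-amino alkoxide (6 with geranyl in place of iodine) | [Li+].[O-]C(N(C)CCN(C)C)c1c(OC)c(C/C=C(\C)CCC=C(C)C)c(OCOC)cc1OCOC | intermediate
9 | 3-geranyl-2-methoxy-4,6-bis(methoxymethoxy)benzaldehyde | O=Cc1c(OC)c(C/C=C(\C)CCC=C(C)C)c(OCOC)cc1OCOC | intermediate
10 | 3-geranyl-4,6-dihydroxy-2-methoxybenzaldehyde | O=Cc1c(OC)c(C/C=C(\C)CCC=C(C)C)c(O)cc1O | intermediate
11 | 4-(tert-butyldimethylsilyloxy)-3-geranyl-6-hydroxy-2-methoxybenzaldehyde | COc1c(C/C=C(\C)CCC=C(C)C)c(O[Si](C)(C)C(C)(C)C)cc(O)c1C=O | intermediate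
12 | (E)-4-(4-hydroxyphenyl)but-3-en-2-one | CC(=O)/C=C/c1ccc(O)cc1 | starting material
13 | (E)-4-[4-(tert-butyldimethylsilyloxy)phenyl]but-3-en-2-one | CC(=O)/C=C/c1ccc(O[Si](C)(C)C(C)(C)C)cc1 | intermediate
14 | (E)-2-[4-(tert-butyldimethylsilyloxy)phenyl]ethenyl acetate | CC(=O)O/C=C/c1ccc(O[Si](C)(C)C(C)(C)C)cc1 | intermediate
15 | (E)-2-(4-hydroxyphenyl)ethenyl acetate | CC(=O)O/C=C/c1ccc(O)cc1 | intermediate
16 | dimethyl acetal of 11 | COc1c(C/C=C(\C)CCC=C(C)C)c(O[Si](C)(C)C(C)(C)C)cc(O)c1C(OC)OC | intermediate
17 | C4-methoxy ortho-quinone methide of ring A (6-(methoxymethylene)cyclohexa-2,4-dienone form) | COC=C1C(=O)C=C(O[Si](C)(C)C(C)(C)C)C(C/C=C(\C)CCC=C(C)C)=C1OC | intermediate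
18 | (2R,3S,4R)-3-acetoxy-7-(tert-butyldimethylsilyloxy)-6-geranyl-2-(4-hydroxyphenyl)-4,5-dimethoxychroman (2,3-trans-3,4-trans) | COc1c(C/C=C(\C)CCC=C(C)C)c(O[Si](C)(C)C(C)(C)C)cc2c1[C@@H](OC)[C@H](OC(C)=O)[C@@H](c1ccc(O)cc1)O2 | intermediate
19 | (2R,3S,4R)-3-acetoxy-7-(tert-butyldimethylsilyloxy)-2-[4-(tert-butyldimethylsilyloxy)phenyl]-6-geranyl-4,5-dimethoxychroman | COc1c(C/C=C(\C)CCC=C(C)C)c(O[Si](C)(C)C(C)(C)C)cc2c1[C@@H](OC)[C@H](OC(C)=O)[C@@H](c1ccc(O[Si](C)(C)C(C)(C)C)cc1)O2 | intermediate
20 | (2R,3S,4R)-3-acetoxy-7-(tert-butyldimethylsilyloxy)-2-[4-(tert-butyldimethylsilyloxy)phenyl]-6-geranyl-5-methoxychroman-4-ol | COc1c(C/C=C(\C)CCC=C(C)C)c(O[Si](C)(C)C(C)(C)C)cc2c1[C@@H](O)[C@H](OC(C)=O)[C@@H](c1ccc(O[Si](C)(C)C(C)(C)C)cc1)O2 | intermediate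
21 | (2R,3R)-3-acetoxy-7-(tert-butyldimethylsilyloxy)-2-[4-(tert-butyldimethylsilyloxy)phenyl]-6-geranyl-5-methoxychroman-4-one | COc1c(C/C=C(\C)CCC=C(C)C)c(O[Si](C)(C)C(C)(C)C)cc2c1C(=O)[C@H](OC(C)=O)[C@@H](c1ccc(O[Si](C)(C)C(C)(C)C)cc1)O2 | intermediate
22 | (2R,3R)-3-acetoxy-6-geranyl-7-hydroxy-2-(4-hydroxyphenyl)-5-methoxychroman-4-one | COc1c(C/C=C(\C)CCC=C(C)C)c(O)cc2c1C(=O)[C@H](OC(C)=O)[C@@H](c1ccc(O)cc1)O2 | intermediate
23 | (2R,3R)-6-geranyl-3,7-dihydroxy-2-(4-hydroxyphenyl)-5-methoxychroman-4-one | COc1c(C/C=C(\C)CCC=C(C)C)c(O)cc2c1C(=O)[C@H](O)[C@@H](c1ccc(O)cc1)O2 | target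

**Count**
Total steps: 15. Longest linear sequence: 12 steps (steps 1–6 and 10–15, from 1); the ring B branch is 3 steps (steps 7–9).

**Steps most likely to fail**

Step 10 (the proposed new method). The quinone methide carries three oxygen donors and may be too weak an electrophile for an alkene whose nucleophilic carbon bears an acyloxy group. The failure processes would then be:
- Friedel–Crafts attack of C8 of the product on the C4 cation, giving 4→8 oligomers;
- ene or Prins reaction at the geranyl alkenes;
- acid methanolysis of the enol ester;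
- weak facial discrimination.

Fallback with known chemistry, setting out from 9 and returning at 23:
- MeMgBr in THF adds to the aldehyde of 9 to give 1-[3-geranyl-2-methoxy-4,6-bis(methoxymethoxy)phenyl]ethanol F1.
- Dess–Martin oxidation gives the acetophenone 1-[3-geranyl-2-methoxy-4,6-bis(methoxymethoxy)phenyl]ethanone F2.
- Claisen–Schmidt condensation with 4-(methoxymethoxy)benzaldehyde (KOH, EtOH) gives the E chalcone F3.
- Juliá–Colonna epoxidation (poly-L-leucine, urea–H2O2, DBU, THF) uses nucleophilic peroxide, which attacks only the enone and not the geranyl alkenes, and should give the (αR,βS)-epoxide F4.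
- HCl in MeOH at 40 °C removes the three MOM groups, and the freed ortho hydroxyl opens the epoxide at the benzylic carbon with inversion to give the 2,3-trans dihydroflavonol 23 directly.

Step 12. The 3-acetoxy carbonyl may take part at the C4 cation. The resulting acetoxonium ion can hand the acetyl group to O4 or lose it altogether, which leaves a free C3 hydroxyl that would be oxidised in step 13.

Fallback that removes the participating group, setting out from 19 and returning at 23:
- i-Bu2AlH (CH2Cl2, −78 °C) cleaves the acetate to the 3-ol F5.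
- TBSOTf and 2,6-lutidine give the 3-O-silyl ether F6.
- PPTS in wet acetone exchanges the C4 methoxy group for hydroxyl to give the 4-ol F7, now without a neighbouring carbonyl.
- Dess–Martin oxidation gives the tris-silyl ketone F8.
- HF·pyridine removes all three silyl groups to give 23, which also avoids any basic step at the end.

Step 4. The one-pot sequence may fail through incomplete iodine–lithium exchange, attack of n-BuLi on the masked aldehyde, protonation of the aryllithium, or γ-attack on geranyl bromide giving the linalyl isomer.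

Fallback by electrophilic C-alkylation, setting out from 1 (with 5) and returning at 9; it also sidesteps the regiochemical question of step 2:
- 1 is C-geranylated with 5 in cold aqueous KOH. Both open ring positions are equivalent, so the regiochemistry is unambiguous, and the SN2 step keeps the E geometry. The product is 3-geranyl-2,4,6-trihydroxybenzaldehyde F9.
- MOMCl (2.2 equiv) and i-Pr2NEt protect the 4-OH and the unhindered 6-OH. The OH that is both chelated and flanked by the geranyl group stays free, giving 3-geranyl-2-hydroxy-4,6-bis(methoxymethoxy)benzaldehyde F10.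
- MeI and K2CO3 in DMF then give 9.

**Further compounds**
F1 | step 10 | 1-[3-geranyl-2-methoxy-4,6-bis(methoxymethoxy)phenyl]ethanol (racemic) | CC(O)c1c(OC)c(C/C=C(\C)CCC=C(C)C)c(OCOC)cc1OCOC
F2 | step 10 | 1-[3-geranyl-2-methoxy-4,6-bis(methoxymethoxy)phenyl]ethanone | CC(=O)c1c(OC)c(C/C=C(\C)CCC=C(C)C)c(OCOC)cc1OCOC
F3 | step 10 | (E)-1-[3-geranyl-2-methoxy-4,6-bis(methoxymethoxy)phenyl]-3-[4-(methoxymethoxy)phenyl]prop-2-en-1-one | O=C(/C=C/c1ccc(OCOC)cc1)c1c(OC)c(C/C=C(\C)CCC=C(C)C)c(OCOC)cc1OCOC
F4 | step 10 | [3-geranyl-2-methoxy-4,6-bis(methoxymethoxy)phenyl]{(2R,3S)-3-[4-(methoxymethoxy)phenyl]oxiran-2-yl}methanone | O=C(c1c(OC)c(C/C=C(\C)CCC=C(C)C)c(OCOC)cc1OCOC)[C@@H]1O[C@H]1c1ccc(OCOC)cc1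
F5 | step 12 | (2R,3S,4R)-7-(tert-butyldimethylsilyloxy)-2-[4-(tert-butyldimethylsilyloxy)phenyl]-6-geranyl-4,5-dimethoxychroman-3-ol | COc1c(C/C=C(\C)CCC=C(C)C)c(O[Si](C)(C)C(C)(C)C)cc2c1[C@@H](OC)[C@H](O)[C@@H](c1ccc(O[Si](C)(C)C(C)(C)C)cc1)O2
F6 | step 12 | (2R,3S,4R)-3,7-bis(tert-butyldimethylsilyloxy)-2-[4-(tert-butyldimethylsilyloxy)phenyl]-6-geranyl-4,5-dimethoxychroman | COc1c(C/C=C(\C)CCC=C(C)C)c(O[Si](C)(C)C(C)(C)C)cc2c1[C@@H](OC)[C@H](O[Si](C)(C)C(C)(C)C)[C@@H](c1ccc(O[Si](C)(C)C(C)(C)C)cc1)O2
F7 | step 12 | (2R,3S,4R)-3,7-bis(tert-butyldimethylsilyloxy)-2-[4-(tert-butyldimethylsilyloxy)phenyl]-6-geranyl-5-methoxychroman-4-ol | COc1c(C/C=C(\C)CCC=C(C)C)c(O[Si](C)(C)C(C)(C)C)cc2c1[C@@H](O)[C@H](O[Si](C)(C)C(C)(C)C)[C@@H](c1ccc(O[Si](C)(C)C(C)(C)C)cc1)O2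
F8 | step 12 | (2R,3R)-3,7-bis(tert-butyldimethylsilyloxy)-2-[4-(tert-butyldimethylsilyloxy)phenyl]-6-geranyl-5-methoxychroman-4-one | COc1c(C/C=C(\C)CCC=C(C)C)c(O[Si](C)(C)C(C)(C)C)cc2c1C(=O)[C@H](O[Si](C)(C)C(C)(C)C)[C@@H](c1ccc(O[Si](C)(C)C(C)(C)C)cc1)O2
F9 | step 4 | 3-geranyl-2,4,6-trihydroxybenzaldehyde | O=Cc1c(O)c(C/C=C(\C)CCC=C(C)C)c(O)cc1O
F10 | step 4 | 3-geranyl-2-hydroxy-4,6-bis(methoxymethoxy)benzaldehyde | O=Cc1c(O)c(C/C=C(\C)CCC=C(C)C)c(OCOC)cc1OCOC
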